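## The problem

Compound 39 is a cembrane-type diterpenoid in which a 14-membered carbocycle (C1–C14) is bridged by a 2,2-dimethyloxolane: the ring oxygen joins C3 to the quaternary carbon C15 (methyls C16 and C17) that sits on C1, C4 carries the oxymethyl carbon C18 as a malonic half ester, C8 the formyl carbon C19 and C12 the methyl C20. Its three stereocentres C1, C3 and C4 (all R) are clustered: C1 and C3 are cis on the oxolane and the C3–O and C4–C18 bonds are anti, so C1, set once by an auxiliary, can relay to C3 through a five-membered ring closure, while C3 and C4 are best made together by a stereospecific addition. The carbocycle holds two trisubstituted alkenes of fixed geometry: the isolated Z-C11=C12 bond, which cannot be corrected later and must come from a stereospecific method, and the conjugated E-C7=C8 enal, which is the thermodynamic isomer and a natural place to close the large ring. The 14-membered ring has to be closed against oligomerisation without disturbing the stereocentres. The enal (electrophilic at C19 and C7, enolisable through C6 and C9) and the malonic half ester (acidic methylene, free acid, easy decarboxylation) tolerate neither hydride, strong base nor heat, and the trisubstituted alkenes together with the tertiary ether at C15 invite transannular cation chemistry in strong acid, so these groups must appear last and under near-neutral conditions. The feature that opens the shortest path is that O–C15–C1–C2–C3 is a five-atom chain and that oxygen on C3 and C18 on C4 are anti: this is the outcome of a 5-exo anti addition of the C15 hydroxyl and a one-carbon unit across an E-C3=C4 alkene.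

## Retrosynthesis

**Malonate last (C18–O acyl bond).** Target 39 is traced to its allyl ester 38, and 38 to hydroxy enal 34 and allyl hydrogen malonate 37, itself made from Meldrum's acid 35 and allyl alcohol 36. Cutting here keeps the acidic 1,3-dicarbonyl unit out of every base- and hydride-mediated step. The allyl group is chosen over tert-butyl or silylethyl esters because it is removed at room temperature by palladium catalysis without acid, base or fluoride. The forward steps must acylate a primary alcohol next to an enal and then unmask one carboxyl without touching it.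

**Oxidation levels at C18 and C19.** Enal 34 comes from diol 33 by chemoselective allylic oxidation, and 33 from macrocyclic diester 32 by one global ester reduction. Carrying C18 as the methyl ester that the key step delivers saves a reduction–protection–deprotection detour. This is safe because the only bases met on the way (a stabilised phosphonate anion, an amidine) are far too weak to enolise a simple ester, so C4 is not at risk. The forward reactions must reduce two esters cleanly and then distinguish an allylic from a saturated primary alcohol.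

**The macrocycle (C7=C8).** Diester 32 is opened at C7=C8 to phosphono aldehyde 31. The competing cuts are worse: C11=C12 has no activating group and is Z, and every sp3–sp3 bond of the ring would need a new pair of functional groups. An intramolecular Horner–Wadsworth–Emmons reaction closes the ring, brings in C19 at the ester level and gives the E-enoate. Aldehyde 31 goes back through alcohol 30 to phosphonate 29, which is cut at C8–C9 into iodide 26 and triethyl phosphonoacetate 27. Iodide 26 comes from alcohol 25 and silyl ether 24. The macrocycle is thereby reduced to an open chain with two differentiated primary termini (PMB ether at C7, TBDPS ether at C9).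

**Oxolane, C3, C4 and C18 in one step (O–C3 and C4–C18).** Oxolane ester 24 is cut at the O–C3 and C4–C18 bonds to the E-alkenyl tertiary alcohol 21. A palladium-mediated alkoxycarbonylation adds the C15 hydroxyl and a carbonyl carbon anti across E-C3=C4. Against stepwise etherification followed by C–C bond formation, this cut fixes C3 and C4 relative to each other by mechanism and delivers C18 with the right carbon count and oxidation level. The precursor has a single stereocentre. The forward step must close 5-exo rather than 6-endo, leave the trisubstituted alkene alone and form C3 cis to C1.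

**The carbinol and C1 (C15–CH3 and C1–C2).** Alcohol 21 comes from benzyl ester 19 by double methyl Grignard addition. Ester 19 comes from imide 18, and 18 from acyl oxazolidinone 10 and E-allylic bromide 16 by Evans alkylation. Cutting C1–C2 uses a reactive allylic electrophile and the most reliable enolate alkylation available, and it brings in the E-alkene with its geometry already set. The alternative cut at C1–C14 would need an unactivated homoallylic halide.

**The allylic bromide.** Bromide 16 goes back to E-allylic alcohol 15, propargylic alcohol 14, PMB ether 12 and pent-4-yn-1-ol 11. Trans-reduction of a propargylic alcohol gives only the E-alkene, and the five-carbon alkynol plus one carbon supplies C2–C7 exactly.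

**The Z-alkene arm (N-acyl bond, then C12–C13).** Imide 10 is made from acid 7 and (S)-4-benzyloxazolidin-2-one 8. Acid 7 is traced through aldehyde 6 and silyl ether 5 to homoallylic alcohol 4, which is cut at C12–C13 into 2-(3-bromopropyl)-1,3-dioxolane 1 and 5-methyl-2,3-dihydrofuran 2. Opening the cyclic enol ether with a Grignard reagent under nickel catalysis replaces the ring oxygen by carbon with retention, which a ketone olefination could not do selectively. This gives the Z-trisubstituted alkene and both chain termini in one step from two commercial compounds.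

## Roads not taken

**Alternative 1:** The C3–C4 bond is made the ring-closing bond. In the open-chain precursor A2, C3 is an aldehyde and C4 is the γ-carbon of an (R)-α-(methoxymethoxy)allyl tributylstannane. BF3·OEt2 would trigger an anti-SE2' addition that closes the 14-membered ring and gives the syn homoallylic alcohol A1 with a Z-enol ether on C4.
- Merits: the macrocycle and both C3 and C4 arise in one reagent-controlled step from a convergent precursor. In ring-forming power and convergence this road is stronger than the chosen one, whose key step closes only the oxolane.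
- Weak points: the enol ether carries two carbons where the target has only C18, so one must be excised oxidatively in the presence of two trisubstituted ring alkenes. The oxolane is still open in A1. The C3–O–C15 ether would then have to be made from a secondary and a tertiary alcohol, either through a C15 cation (elimination, transannular capture by C11=C12) or by inversion at C3, which would demand the opposite C3 configuration from the allylation. The stannane must be made enantiopure, and its facial preference has to match the remote C1 centre.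
- Comparison: up to the macrocycle the step count is similar or slightly better, but the repairs after A1 cost that back. The chosen plan sets against it that oxolane, C3, C4 and a correctly sized C18 arise together, and that ring closure is left to an olefination that also installs C19.

**Alternative 2:** The oxolane is built by a Prins–pinacol cascade, cutting C2–C3 and C1–C15. SnCl4 would open a cyclic acetal that ties the C3 carbon to the oxygens on C14 and C15. The vinyl terminus C2 attacks the oxocarbenium ion at C3, and C15 then shifts from C14 to C1, giving the 3-formyl-2,2-dimethyloxolane A3 with C14 as an aldehyde.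
- Merits: one ring and two C–C bonds form in one step. The cis relation of C1 and C3 follows from a chair transition state with the C3 substituent equatorial. This is a better-founded source of the 1,3-relationship than the envelope preference relied on in the chosen key step, and here the alternative is stronger.
- Weak points: C4 must already be in place, α to the oxocarbenium carbon, where it can epimerise through the enol ether and exerts only modest 1,2-induction. The absolute sense at C1 and C3 derives from a carbinol centre that is destroyed in the step. A3 carries only the C5–C7 arm, so the whole C13–C9 arm with its Z-alkene still has to be attached to the C14 aldehyde by olefination and reduction.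
- Comparison: the chosen plan is weaker in its C1-to-C3 relay. It sets against this the mechanistic coupling of C3 to C4 and a precursor that already carries both arms, so fewer steps follow the key step.

**Alternative 3:** C1 is taken from the chiral pool. (1R,5R)-α-Pinene A6 would be degraded to the cyclobutanone A5. A peracid Baeyer–Villiger oxidation, in which the quaternary C15 migrates from the carbonyl carbon C3 to oxygen, expands the four-membered ring to terpenylic acid A4, the γ-lactone form of the oxolane.
- Merits: C1 needs no auxiliary, the regiochemistry of oxygen insertion is secure, and the C15–O bond and gem-dimethyl group come for nothing. In sourcing absolute configuration and in certainty of the ring oxygen this road is better.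
- Weak points: C3 is a lactone carbonyl in A4. Turning it into the stereocentre that bears C4 needs an oxocarbenium addition that controls C3 (cis to C1) and C4 at once, two centres with no mechanistic link. C13 is a carboxyl carbon that must become the allylic methylene of a Z-trisubstituted alkene, for which ketone olefination is unselective. Several degradative steps are spent before any target bond is made.
- Comparison: the chosen plan pays two auxiliary steps. In return it gets a Z-alkene by a stereospecific coupling and a C3/C4 pair by a stereospecific addition.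

Key step: step 13

## Route

Remark: C8 in 29–31 forms as a mixture of epimers and is left unassigned, since it becomes sp2 in step 19.

Step 1
Reactants: 1 2-(3-bromopropyl)-1,3-dioxolane; 2 5-methyl-2,3-dihydrofuran
Product: 4 (3Z)-7-(1,3-dioxolan-2-yl)-4-methylhept-3-en-1-ol, via Grignard reagent 3 (not isolated)
Conditions: Mg, THF, 25 °C; then 2, Ni(dppp)Cl2 (5 mol %), toluene, 70 °C; H2O
Reagents that add atoms: none
Why: Kumada-type nickel-catalysed coupling of a cyclic enol ether: zerovalent nickel inserts into the vinylic C–O bond of 2, Grignard 3 transmetalates and reductive elimination puts the alkyl chain where oxygen was, with retention, so the hydroxyethyl arm and the new chain are cis (Z-C11=C12); the bidentate dppp ligand suppresses β-hydride elimination.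

Step 2
Reactants: 4 (3Z)-7-(1,3-dioxolan-2-yl)-4-methylhept-3-en-1-ol
Product: 5 tert-butyl{[(3Z)-7-(1,3-dioxolan-2-yl)-4-methylhept-3-en-1-yl]oxy}diphenylsilane
Conditions: TBDPSCl, imidazole, CH2Cl2, rt
Reagents that add atoms: tert-butyl(chloro)diphenylsilane, CC(C)(C)[Si](Cl)(c1ccccc1)c1ccccc1
Why: Standard silylation of a primary alcohol; the bulky TBDPS ether is chosen because it survives the aqueous acid of step 3 and the buffered methanol of step 13.

Step 3
Reactants: 5 tert-butyl{[(3Z)-7-(1,3-dioxolan-2-yl)-4-methylhept-3-en-1-yl]oxy}diphenylsilane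
Product: 6 (5Z)-8-{[tert-butyl(diphenyl)silyl]oxy}-5-methyloct-5-enal
Conditions: 1 M aq. HCl, THF, rt
Reagents that add atoms: water, O
Why: Acid-catalysed acetal hydrolysis; a primary TBDPS ether and a trisubstituted alkene are stable to dilute aqueous HCl at room temperature.

Step 4
Reactants: 6 (5Z)-8-{[tert-butyl(diphenyl)silyl]oxy}-5-methyloct-5-enal
Product: 7 (5Z)-8-{[tert-butyl(diphenyl)silyl]oxy}-5-methyloct-5-enoic acid
Conditions: NaClO2, NaH2PO4, 2-methylbut-2-ene, t-BuOH/H2O, rt
Reagents that add atoms: sodium chlorite, [Na+].[O-]Cl=O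
Why: Pinnick oxidation; chlorite oxidises only the aldehyde, and 2-methylbut-2-ene scavenges HOCl before it can reach the trisubstituted alkene.

Step 5
Reactants: 7 (5Z)-8-{[tert-butyl(diphenyl)silyl]oxy}-5-methyloct-5-enoic acid; 8 (S)-4-benzyl-1,3-oxazolidin-2-one
Product: 10 (4S)-4-benzyl-3-[(5Z)-8-{[tert-butyl(diphenyl)silyl]oxy}-5-methyloct-5-enoyl]-1,3-oxazolidin-2-one, via mixed pivalic anhydride 9 (not isolated)
Conditions: t-BuCOCl, Et3N, THF, −20 °C; then 8, LiCl, −20 °C → rt
Reagents that add atoms: none
Why: N-Acylation of the oxazolidinone through the mixed pivalic anhydride; attack occurs at the less hindered acyl carbon, and LiCl/Et3N activate the oxazolidinone without a strong base.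

Step 6
Reactants: 11 pent-4-yn-1-ol
Product: 12 1-methoxy-4-[(pent-4-yn-1-yloxy)methyl]benzene
Conditions: NaH, PMBCl, Bu4NI (cat.), THF, 0 °C → rt
Reagents that add atoms: 4-methoxybenzyl chloride, COc1ccc(CCl)cc1
Why: Williamson etherification; the PMB ether is orthogonal to TBDPS and is later removed oxidatively under neutral conditions.

Step 7
Reactants: 12 1-methoxy-4-[(pent-4-yn-1-yloxy)methyl]benzene
Product: 14 6-[(4-methoxybenzyl)oxy]hex-2-yn-1-ol, via lithium acetylide 13 (not isolated)
Conditions: n-BuLi, THF, −78 °C; (CH2O)n, −78 °C → rt; H2O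
Reagents that add atoms: formaldehyde (as paraformaldehyde), C=O
Why: Deprotonation of the terminal alkyne and addition of the acetylide to formaldehyde, a standard one-carbon homologation that supplies C2.

Step 8
Reactants: 14 6-[(4-methoxybenzyl)oxy]hex-2-yn-1-ol
Product: 15 (2E)-6-[(4-methoxybenzyl)oxy]hex-2-en-1-ol
Conditions: LiAlH4, THF, 0 °C → rt; H2O
Reagents that add atoms: none
Why: Hydroxyl-directed trans-hydroalumination of the propargylic alcohol and protonolysis give only the E-allylic alcohol, which fixes the E-C3=C4 geometry needed in step 13.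

Step 9
Reactants: 15 (2E)-6-[(4-methoxybenzyl)oxy]hex-2-en-1-ol
Product: 16 1-({[(4E)-6-bromohex-4-en-1-yl]oxy}methyl)-4-methoxybenzene
Conditions: CBr4, PPh3, CH2Cl2, 0 °C
Reagents that add atoms: carbon tetrabromide, BrC(Br)(Br)Br
Why: Appel bromination under neutral conditions converts the primary allylic alcohol into the allylic bromide without transposition or loss of E geometry.

Step 10
Reactants: 10 (4S)-4-benzyl-3-[(5Z)-8-{[tert-butyl(diphenyl)silyl]oxy}-5-methyloct-5-enoyl]-1,3-oxazolidin-2-one; 16 1-({[(4E)-6-bromohex-4-en-1-yl]oxy}methyl)-4-methoxybenzene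
Product: 18 (4S)-4-benzyl-3-[(2R,4E)-2-[(3Z)-6-{[tert-butyl(diphenyl)silyl]oxy}-3-methylhex-3-en-1-yl]-8-[(4-methoxybenzyl)oxy]oct-4-enoyl]-1,3-oxazolidin-2-one, via sodium Z-enolate 17 (not isolated)
Conditions: NaN(SiMe3)2, THF, −78 °C; then 16, −78 → −40 °C
Reagents that add atoms: none
Why: Evans asymmetric alkylation: the chelated sodium Z-enolate 17 is attacked by the reactive allylic bromide on the face opposite the benzyl group of the (S)-auxiliary, which sets C1 as R (the same sense as the allylation of the propionyl imide).

Step 11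
Reactants: 18 (4S)-4-benzyl-3-[(2R,4E)-2-[(3Z)-6-{[tert-butyl(diphenyl)silyl]oxy}-3-methylhex-3-en-1-yl]-8-[(4-methoxybenzyl)oxy]oct-4-enoyl]-1,3-oxazolidin-2-one
Product: 19 benzyl (2R,4E)-2-[(3Z)-6-{[tert-butyl(diphenyl)silyl]oxy}-3-methylhex-3-en-1-yl]-8-[(4-methoxybenzyl)oxy]oct-4-enoate
Conditions: LiOCH2Ph (from BnOH, n-BuLi), THF, 0 °C; H2O
Reagents that add atoms: benzyl alcohol (as lithium benzyloxide), OCc1ccccc1
Why: Transesterification of the imide with lithium benzyloxide attacks the exocyclic carbonyl selectively and releases the auxiliary without epimerising the α-centre.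

Step 12
Reactants: 19 benzyl (2R,4E)-2-[(3Z)-6-{[tert-butyl(diphenyl)silyl]oxy}-3-methylhex-3-en-1-yl]-8-[(4-methoxybenzyl)oxy]oct-4-enoate
Product: 21 (3R,5E)-3-[(3Z)-6-{[tert-butyl(diphenyl)silyl]oxy}-3-methylhex-3-en-1-yl]-9-[(4-methoxybenzyl)oxy]-2-methylnon-5-en-2-ol, via methyl ketone 20 (not isolated)
Conditions: MeMgBr (4 equiv), THF, 0 °C → rt; H2O
Reagents that add atoms: methylmagnesium bromide, C[Mg]Br
Why: Double Grignard addition to the ester through methyl ketone 20 gives the gem-dimethyl carbinol; addition to the ketone is faster than its enolisation, so C1 is retained.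

Step 13
Reactants: 21 (3R,5E)-3-[(3Z)-6-{[tert-butyl(diphenyl)silyl]oxy}-3-methylhex-3-en-1-yl]-9-[(4-methoxybenzyl)oxy]-2-methylnon-5-en-2-ol
Product: 24 methyl (2S)-2-[(2R,4R)-4-[(3Z)-6-{[tert-butyl(diphenyl)silyl]oxy}-3-methylhex-3-en-1-yl]-5,5-dimethyloxolan-2-yl]-5-[(4-methoxybenzyl)oxy]pentanoate, via alkylpalladium chloride 22 (not isolated), via acylpalladium chloride 23 (not isolated)
Conditions: PdCl2 (10 mol %), CuCl2 (3 equiv), NaOAc (3 equiv), CO (1 atm), MeOH, rt
Reagents that add atoms: carbon monoxide, [C-]#[O+]; methanol, CO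
Why: Divalent palladium coordinates the E-C3=C4 alkene and the C15 hydroxyl attacks C3 from the face opposite the metal (anti oxypalladation), closing the oxolane and leaving the C4–Pd bond of 22; CO inserts with retention to give 23, methanolysis releases the C18 methyl ester and zerovalent palladium, and CuCl2 reoxidises it. The closest known reaction type is the intramolecular alkoxycarbonylation of γ-hydroxy alkenes with PdCl2, CuCl2 and CO in methanol, which is stereospecifically anti on 1,2-disubstituted alkenes. The oxolane closes in the 5-exo-trig mode; 6-endo attack at C4 is stereoelectronically disfavoured, and 6-exo attack on C11=C12 is disfavoured because divalent palladium binds the less substituted alkene and the gem-dimethyl carbinol is held next to C3. C4 is fixed relative to C3 by anti addition across the E-alkene followed by retentive insertion. C3 is fixed relative to C1 by an envelope transition state in which the C14 chain on C1 and the metal-bound alkene on C3 are both pseudo-equatorial and avoid the syn methyl on C15, which gives the cis-oxolane. The CO atmosphere saturates palladium so that insertion outruns β-hydride elimination from C4. NaOAc takes up the HCl formed, so the silyl ether, the tertiary ether and the trisubstituted alkene never meet strong acid.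

Step 14
Reactants: 24 methyl (2S)-2-[(2R,4R)-4-[(3Z)-6-{[tert-butyl(diphenyl)silyl]oxy}-3-methylhex-3-en-1-yl]-5,5-dimethyloxolan-2-yl]-5-[(4-methoxybenzyl)oxy]pentanoate
Product: 25 methyl (2S)-2-[(2R,4R)-4-[(3Z)-6-hydroxy-3-methylhex-3-en-1-yl]-5,5-dimethyloxolan-2-yl]-5-[(4-methoxybenzyl)oxy]pentanoate
Conditions: Bu4NF, AcOH, THF, rt
Reagents that add atoms: none
Why: Fluoride cleaves the silyl ether; buffering with AcOH keeps the medium non-basic, so the β-alkoxy ester at C4 neither epimerises nor opens by retro-oxa-Michael reaction.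

Step 15
Reactants: 25 methyl (2S)-2-[(2R,4R)-4-[(3Z)-6-hydroxy-3-methylhex-3-en-1-yl]-5,5-dimethyloxolan-2-yl]-5-[(4-methoxybenzyl)oxy]pentanoate
Product: 26 methyl (2S)-2-[(2R,4R)-4-[(3Z)-6-iodo-3-methylhex-3-en-1-yl]-5,5-dimethyloxolan-2-yl]-5-[(4-methoxybenzyl)oxy]pentanoate
Conditions: I2, PPh3, imidazole, CH2Cl2, 0 °C → rt
Reagents that add atoms: iodine, II
Why: Appel-type iodination of the primary alcohol under neutral conditions; ester, PMB ether and alkenes are inert.

Step 16
Reactants: 26 methyl (2S)-2-[(2R,4R)-4-[(3Z)-6-iodo-3-methylhex-3-en-1-yl]-5,5-dimethyloxolan-2-yl]-5-[(4-methoxybenzyl)oxy]pentanoate; 27 triethyl phosphonoacetate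
Product: 29 ethyl (5Z)-2-(diethoxyphosphoryl)-8-[(3R,5R)-5-[(2S)-1-methoxy-5-[(4-methoxybenzyl)oxy]-1-oxopentan-2-yl]-2,2-dimethyloxolan-3-yl]-6-methyloct-5-enoate (mixture of C2 epimers), via sodium phosphonoacetate 28 (not isolated)
Conditions: 27 (1.5 equiv), NaH (1.4 equiv), DMF, 0 °C; then 26, 50 °C
Reagents that add atoms: none
Why: Alkylation of the sodium salt 28 of triethyl phosphonoacetate by a primary iodide, the standard route to α-substituted phosphonoacetates; the soft, weakly basic carbanion, kept in excess over NaH, favours substitution over elimination to the 1,3-diene and cannot enolise the C18 ester.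

Step 17
Reactants: 29 ethyl (5Z)-2-(diethoxyphosphoryl)-8-[(3R,5R)-5-[(2S)-1-methoxy-5-[(4-methoxybenzyl)oxy]-1-oxopentan-2-yl]-2,2-dimethyloxolan-3-yl]-6-methyloct-5-enoate
Product: 30 ethyl (5Z)-2-(diethoxyphosphoryl)-8-[(3R,5R)-5-[(2S)-5-hydroxy-1-methoxy-1-oxopentan-2-yl]-2,2-dimethyloxolan-3-yl]-6-methyloct-5-enoate
Conditions: DDQ, CH2Cl2/pH 7 buffer, 0 °C
Reagents that add atoms: none
Why: Oxidative cleavage of the PMB ether by DDQ in wet CH2Cl2 through the benzylic oxocarbenium ion; the conditions are neutral, so phosphonate, esters and alkenes survive.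

Step 18
Reactants: 30 ethyl (5Z)-2-(diethoxyphosphoryl)-8-[(3R,5R)-5-[(2S)-5-hydroxy-1-methoxy-1-oxopentan-2-yl]-2,2-dimethyloxolan-3-yl]-6-methyloct-5-enoate
Product: 31 ethyl (5Z)-2-(diethoxyphosphoryl)-8-[(3R,5R)-5-[(2S)-1-methoxy-1,5-dioxopentan-2-yl]-2,2-dimethyloxolan-3-yl]-6-methyloct-5-enoate
Conditions: Dess–Martin periodinane, CH2Cl2, rt
Reagents that add atoms: none
Why: Dess–Martin oxidation of the primary alcohol to the aldehyde under non-basic conditions, so the phosphonoacetate is not deprotonated before dilution.

Step 19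
Reactants: 31 ethyl (5Z)-2-(diethoxyphosphoryl)-8-[(3R,5R)-5-[(2S)-1-methoxy-1,5-dioxopentan-2-yl]-2,2-dimethyloxolan-3-yl]-6-methyloct-5-enoate
Product: 32 macrocyclic diester: (1R,3R,4S,7E,11Z)-3,15-epoxycembra-7,11-diene carrying CO2Me as C18 on C4 and CO2Et as C19 on C8
Conditions: LiCl, DBU, MeCN, rt, slow addition of 31 (final ca. 1 mM)
Reagents that add atoms: none
Why: Intramolecular Horner–Wadsworth–Emmons olefination under Masamune–Roush conditions at high dilution; the lithium-chelated α-substituted phosphonoacetate gives the E-enoate (ester trans to C6), which is the C7=C8 geometry of the target, and the amidine base is too weak to touch the C4 ester.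

Step 20
Reactants: 32 macrocyclic diester
Product: 33 (1R,3R,4R,7E,11Z)-3,15-epoxycembra-7,11-diene-18,19-diol
Conditions: i-Bu2AlH (excess), CH2Cl2, −78 → 0 °C; aq. potassium sodium tartrate
Reagents that add atoms: none
Why: i-Bu2AlH reduces the conjugated ethyl ester 1,2 to the allylic alcohol and the saturated methyl ester to the primary alcohol in one operation; no other reducible group is present.

Step 21
Reactants: 33 (1R,3R,4R,7E,11Z)-3,15-epoxycembra-7,11-diene-18,19-diol
Product: 34 (1R,3R,4R,7E,11Z)-3,15-epoxy-18-hydroxycembra-7,11-dien-19-al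
Conditions: MnO2, CH2Cl2, rt
Reagents that add atoms: none
Why: Activated MnO2 oxidises allylic alcohols far faster than saturated primary alcohols, so only C19 becomes the aldehyde, with retention of alkene geometry; the two hydroxyls are told apart without a protecting group.

Step 22
Reactants: 35 2,2-dimethyl-1,3-dioxane-4,6-dione (Meldrum's acid); 36 prop-2-en-1-ol
Product: 37 3-oxo-3-(prop-2-en-1-yloxy)propanoic acid (allyl hydrogen malonate)
Conditions: toluene, 100 °C
Reagents that add atoms: none
Why: Alcoholysis of Meldrum's acid: the alcohol opens the dioxanedione and acetone is expelled, giving the malonic monoester directly.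

Step 23
Reactants: 34 (1R,3R,4R,7E,11Z)-3,15-epoxy-18-hydroxycembra-7,11-dien-19-al; 37 3-oxo-3-(prop-2-en-1-yloxy)propanoic acid
Product: 38 allyl malonate of 34: (1R,3R,4R,7E,11Z)-3,15-epoxy-19-oxocembra-7,11-dien-18-yl prop-2-en-1-yl propanedioate
Conditions: DCC, DMAP (cat.), CH2Cl2, 0 °C
Reagents that add atoms: none
Why: Steglich esterification; malonic half esters are activated by DCC very rapidly, so the primary C18 hydroxyl is acylated at 0 °C while the enal is untouched.

Step 24
Reactants: 38 allyl malonate of 34
Product: 39 3-{[(1R,3R,4R,7E,11Z)-3,15-epoxy-19-oxocembra-7,11-dien-18-yl]oxy}-3-oxopropanoic acid (CNP0170412.1)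
Conditions: Pd(PPh3)4 (5 mol %), PhNHMe, THF, rt; dilute aq. citric acid
Reagents that add atoms: none
Why: Tsuji–Trost deallylation: zerovalent palladium ionises the allyl ester to a π-allyl complex and the carboxylate, and the weakly basic N-methylaniline takes up the allyl group; the medium is neutral and at room temperature, so the enal, the alkenes and the malonic half ester (no decarboxylation) are preserved.

## Compound list

1 | 2-(3-bromopropyl)-1,3-dioxolane | BrCCCC1OCCO1 | starting material
2 | 5-methyl-2,3-dihydrofuran | CC1=CCCO1 | starting material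
3 | [3-(1,3-dioxolan-2-yl)propyl]magnesium bromide (not isolated) | Br[Mg]CCCC1OCCO1 | intermediate
4 | (3Z)-7-(1,3-dioxolan-2-yl)-4-methylhept-3-en-1-ol | OCC/C=C(C)\CCCC1OCCO1 | intermediate
5 | tert-butyl{[(3Z)-7-(1,3-dioxolan-2-yl)-4-methylhept-3-en-1-yl]oxy}diphenylsilane | CC(C)(C)[Si](c1ccccc1)(c1ccccc1)OCC/C=C(C)\CCCC1OCCO1 | intermediate
6 | (5Z)-8-{[tert-butyl(diphenyl)silyl]oxy}-5-methyloct-5-enal | CC(C)(C)[Si](c1ccccc1)(c1ccccc1)OCC/C=C(C)\CCCC=O | intermediate
7 | (5Z)-8-{[tert-butyl(diphenyl)silyl]oxy}-5-methyloct-5-enoic acid | CC(C)(C)[Si](c1ccccc1)(c1ccccc1)OCC/C=C(C)\CCCC(=O)O | intermediate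
8 | (S)-4-benzyl-1,3-oxazolidin-2-one | O=C1N[C@@H](Cc2ccccc2)CO1 | starting material
9 | mixed anhydride of 7 with pivalic acid (not isolated) | CC(C)(C)[Si](c1ccccc1)(c1ccccc1)OCC/C=C(C)\CCCC(=O)OC(=O)C(C)(C)C | intermediate
10 | (4S)-4-benzyl-3-[(5Z)-8-{[tert-butyl(diphenyl)silyl]oxy}-5-methyloct-5-enoyl]-1,3-oxazolidin-2-one | CC(C)(C)[Si](c1ccccc1)(c1ccccc1)OCC/C=C(C)\CCCC(=O)N1[C@@H](Cc2ccccc2)COC1=O | intermediate
11 | pent-4-yn-1-ol | C#CCCCO | starting material
12 | 1-methoxy-4-[(pent-4-yn-1-yloxy)methyl]benzene | C#CCCCOCc1ccc(OC)cc1 | intermediate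
13 | {5-[(4-methoxybenzyl)oxy]pent-1-yn-1-yl}lithium (not isolated) | [Li]C#CCCCOCc1ccc(OC)cc1 | intermediate
14 | 6-[(4-methoxybenzyl)oxy]hex-2-yn-1-ol | OCC#CCCCOCc1ccc(OC)cc1 | intermediate
15 | (2E)-6-[(4-methoxybenzyl)oxy]hex-2-en-1-ol | OC/C=C/CCCOCc1ccc(OC)cc1 | intermediate
16 | 1-({[(4E)-6-bromohex-4-en-1-yl]oxy}methyl)-4-methoxybenzene | BrC/C=C/CCCOCc1ccc(OC)cc1 | intermediate
17 | sodium Z-enolate of 10 (not isolated) | [Na]O/C(=C\CC/C(C)=C\CCO[Si](c1ccccc1)(c1ccccc1)C(C)(C)C)N1[C@@H](Cc2ccccc2)COC1=O | intermediate
18 | (4S)-4-benzyl-3-[(2R,4E)-2-[(3Z)-6-{[tert-butyl(diphenyl)silyl]oxy}-3-methylhex-3-en-1-yl]-8-[(4-methoxybenzyl)oxy]oct-4-enoyl]-1,3-oxazolidin-2-one | CC(C)(C)[Si](c1ccccc1)(c1ccccc1)OCC/C=C(C)\CC[C@H](C/C=C/CCCOCc1ccc(OC)cc1)C(=O)N1[C@@H](Cc2ccccc2)COC1=O | intermediate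
19 | benzyl (2R,4E)-2-[(3Z)-6-{[tert-butyl(diphenyl)silyl]oxy}-3-methylhex-3-en-1-yl]-8-[(4-methoxybenzyl)oxy]oct-4-enoate | CC(C)(C)[Si](c1ccccc1)(c1ccccc1)OCC/C=C(C)\CC[C@H](C/C=C/CCCOCc1ccc(OC)cc1)C(=O)OCc1ccccc1 | intermediate
20 | (3R,5E)-3-[(3Z)-6-{[tert-butyl(diphenyl)silyl]oxy}-3-methylhex-3-en-1-yl]-9-[(4-methoxybenzyl)oxy]non-5-en-2-one (not isolated) | CC(C)(C)[Si](c1ccccc1)(c1ccccc1)OCC/C=C(C)\CC[C@H](C/C=C/CCCOCc1ccc(OC)cc1)C(C)=O | intermediate
21 | (3R,5E)-3-[(3Z)-6-{[tert-butyl(diphenyl)silyl]oxy}-3-methylhex-3-en-1-yl]-9-[(4-methoxybenzyl)oxy]-2-methylnon-5-en-2-ol | CC(C)(C)[Si](c1ccccc1)(c1ccccc1)OCC/C=C(C)\CC[C@H](C/C=C/CCCOCc1ccc(OC)cc1)C(C)(C)O | intermediate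
22 | C4 alkylpalladium chloride of the cis-oxolane (not isolated) | COc1ccc(COCCC[C@H]([Pd]Cl)[C@H]2C[C@@H](CC/C(C)=C\CCO[Si](c3ccccc3)(c3ccccc3)C(C)(C)C)C(C)(C)O2)cc1 | intermediate
23 | C18 acylpalladium chloride of the cis-oxolane (not isolated) | COc1ccc(COCCC[C@H](C(=O)[Pd]Cl)[C@H]2C[C@@H](CC/C(C)=C\CCO[Si](c3ccccc3)(c3ccccc3)C(C)(C)C)C(C)(C)O2)cc1 | intermediate
24 | methyl (2S)-2-[(2R,4R)-4-[(3Z)-6-{[tert-butyl(diphenyl)silyl]oxy}-3-methylhex-3-en-1-yl]-5,5-dimethyloxolan-2-yl]-5-[(4-methoxybenzyl)oxy]pentanoate | COc1ccc(COCCC[C@H](C(=O)OC)[C@H]2C[C@@H](CC/C(C)=C\CCO[Si](c3ccccc3)(c3ccccc3)C(C)(C)C)C(C)(C)O2)cc1 | intermediate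
25 | methyl (2S)-2-[(2R,4R)-4-[(3Z)-6-hydroxy-3-methylhex-3-en-1-yl]-5,5-dimethyloxolan-2-yl]-5-[(4-methoxybenzyl)oxy]pentanoate | COc1ccc(COCCC[C@H](C(=O)OC)[C@H]2C[C@@H](CC/C(C)=C\CCO)C(C)(C)O2)cc1 | intermediate
26 | methyl (2S)-2-[(2R,4R)-4-[(3Z)-6-iodo-3-methylhex-3-en-1-yl]-5,5-dimethyloxolan-2-yl]-5-[(4-methoxybenzyl)oxy]pentanoate | COc1ccc(COCCC[C@H](C(=O)OC)[C@H]2C[C@@H](CC/C(C)=C\CCI)C(C)(C)O2)cc1 | intermediate
27 | triethyl phosphonoacetate | CCOC(=O)CP(=O)(OCC)OCC | starting material
28 | sodium salt of triethyl phosphonoacetate (not isolated) | [Na+].CCOC(=O)[CH-]P(=O)(OCC)OCC | intermediate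
29 | ethyl (5Z)-2-(diethoxyphosphoryl)-8-[(3R,5R)-5-[(2S)-1-methoxy-5-[(4-methoxybenzyl)oxy]-1-oxopentan-2-yl]-2,2-dimethyloxolan-3-yl]-6-methyloct-5-enoate (C2 epimers) | COc1ccc(COCCC[C@H](C(=O)OC)[C@H]2C[C@@H](CC/C(C)=C\CCC(C(=O)OCC)P(=O)(OCC)OCC)C(C)(C)O2)cc1 | intermediate
30 | ethyl (5Z)-2-(diethoxyphosphoryl)-8-[(3R,5R)-5-[(2S)-5-hydroxy-1-methoxy-1-oxopentan-2-yl]-2,2-dimethyloxolan-3-yl]-6-methyloct-5-enoate (C2 epimers) | OCCC[C@H](C(=O)OC)[C@H]1C[C@@H](CC/C(C)=C\CCC(C(=O)OCC)P(=O)(OCC)OCC)C(C)(C)O1 | intermediate
31 | ethyl (5Z)-2-(diethoxyphosphoryl)-8-[(3R,5R)-5-[(2S)-1-methoxy-1,5-dioxopentan-2-yl]-2,2-dimethyloxolan-3-yl]-6-methyloct-5-enoate (C2 epimers) | O=CCC[C@H](C(=O)OC)[C@H]1C[C@@H](CC/C(C)=C\CCC(C(=O)OCC)P(=O)(OCC)OCC)C(C)(C)O1 | intermediate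
32 | macrocyclic diester: (1R,3R,4S,7E,11Z)-3,15-epoxycembra-7,11-diene with CO2Me (C18) on C4 and CO2Et (C19) on C8 | C/C1=C/CC/C(C(=O)OCC)=C\CC[C@H](C(=O)OC)[C@H]2C[C@@H](CC1)C(C)(C)O2 | intermediate
33 | (1R,3R,4R,7E,11Z)-3,15-epoxycembra-7,11-diene-18,19-diol | C/C1=C/CC/C(CO)=C\CC[C@H](CO)[C@H]2C[C@@H](CC1)C(C)(C)O2 | intermediate
34 | (1R,3R,4R,7E,11Z)-3,15-epoxy-18-hydroxycembra-7,11-dien-19-al | C/C1=C/CC/C(C=O)=C\CC[C@H](CO)[C@H]2C[C@@H](CC1)C(C)(C)O2 | intermediate
35 | 2,2-dimethyl-1,3-dioxane-4,6-dione (Meldrum's acid) | CC1(C)OC(=O)CC(=O)O1 | starting material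
36 | prop-2-en-1-ol | C=CCO | starting material
37 | 3-oxo-3-(prop-2-en-1-yloxy)propanoic acid | C=CCOC(=O)CC(=O)O | intermediate
38 | (1R,3R,4R,7E,11Z)-3,15-epoxy-19-oxocembra-7,11-dien-18-yl prop-2-en-1-yl propanedioate | C/C1=C/CC/C(C=O)=C\CC[C@H](COC(=O)CC(=O)OCC=C)[C@H]2C[C@@H](CC1)C(C)(C)O2 | intermediate
39 | 3-{[(1R,3R,4R,7E,11Z)-3,15-epoxy-19-oxocembra-7,11-dien-18-yl]oxy}-3-oxopropanoic acid (CNP0170412.1) | C/C1=C/CC/C(C=O)=C\CC[C@H](COC(=O)CC(=O)O)[C@H]2C[C@@H](CC1)C(C)(C)O2 | target

## Step count and risks

Total: 24 steps. Longest linear sequence: 19 steps (steps 1–5, 10–21, 23 and 24).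

**Step 13 (key step).** The most likely failure is insufficient facial discrimination in the oxypalladation. The envelope preference that places C3 cis to C1 is a conformational bias, not a mechanistic requirement, so the trans-oxolane (C3 and C4 both inverted) could form alongside. Lesser risks are β-hydride elimination from C4 if CO insertion is slow, and acid-promoted addition of the hydroxyl to C11=C12 if buffering fails.
Fallback: setting out from 21, the ring is closed with Hg(OCOCF3)2 in MeCN. Anti oxymercuration is reversible, so the more stable cis-oxolane can accumulate under equilibration. Exchange with aqueous NaCl gives the C4 organomercury chloride F1. F1 is then transmetalated to palladium and methoxycarbonylated with retention at C4 (PdCl2, LiCl, CO, MeOH, CuCl2 as reoxidant), which returns to 24.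

**Step 19.** Ring closure at C7=C8 may be slower than intermolecular olefination, which leads to oligomerisation, and the constraint of the forming ring may erode the E-selectivity of the α-substituted phosphonoacetate.
Fallback: setting out from 29, olefination with aqueous formaldehyde and K2CO3 gives the α-methylene ester F2. DDQ then gives the alcohol F3, Dess–Martin periodinane the aldehyde F4, and Ph3P=CH2 the terminal alkene F5. Ring-closing metathesis of F5 with the second-generation Grubbs catalyst in dilute toluene forms C7=C8 with loss of ethene and returns to 32.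

**Step 16.** Substitution at the homoallylic iodide by the stabilised anion may be slow. It then competes with elimination to the 1,3-diene and with a second alkylation of the product.
Fallback: setting out from 26, zinc insertion (Zn, LiCl, THF) gives the alkylzinc iodide F6, which tolerates the ester. Negishi coupling with ethyl 2-bromoacrylate under Pd(PPh3)4 catalysis gives the α-methylene ester F2, which continues through the alcohol F3, the aldehyde F4 and the terminal alkene F5 to the ring-closing metathesis and rejoins the route at 32.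

**Step 1.** The alkylnickel intermediate may undergo β-hydride elimination, which reduces the enol ether instead of coupling it, or isomerisation, which erodes the Z geometry. The acetal-bearing Grignard reagent may also degrade at the coupling temperature.
Fallback: setting out from 1 (through Grignard reagent 3), CuBr·SMe2 gives the alkylcopper, which adds syn across propyne at −25 °C to the (Z)-alkenylcopper F7. Activation as the mixed cuprate with 1-lithiopent-1-yne and trapping with ethylene oxide, with retention, returns to 4.

**Step 24.** The amine scavenger may add reversibly to the enal, or the π-allyl complex may be captured by the malonate carbon instead of the scavenger, either of which would cut the recovery of the free half ester.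
Fallback: setting out from 34, heating with Meldrum's acid 35 in toluene at 80 °C opens the dioxanedione with the C18 hydroxyl and expels acetone, which gives 39 directly without an allyl ester or palladium.

## Further compounds

F1 | step 13 | C4 organomercury chloride of the cis-oxolane | COc1ccc(COCCC[C@H]([Hg]Cl)[C@H]2C[C@@H](CC/C(C)=C\CCO[Si](c3ccccc3)(c3ccccc3)C(C)(C)C)C(C)(C)O2)cc1
F2 | step 19 | α-methylene ester: ethyl (5Z)-8-[(3R,5R)-5-[(2S)-1-methoxy-5-[(4-methoxybenzyl)oxy]-1-oxopentan-2-yl]-2,2-dimethyloxolan-3-yl]-6-methyl-2-methylideneoct-5-enoate | COc1ccc(COCCC[C@H](C(=O)OC)[C@H]2C[C@@H](CC/C(C)=C\CCC(=C)C(=O)OCC)C(C)(C)O2)cc1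
F3 | step 19 | alcohol: ethyl (5Z)-8-[(3R,5R)-5-[(2S)-5-hydroxy-1-methoxy-1-oxopentan-2-yl]-2,2-dimethyloxolan-3-yl]-6-methyl-2-methylideneoct-5-enoate | OCCC[C@H](C(=O)OC)[C@H]1C[C@@H](CC/C(C)=C\CCC(=C)C(=O)OCC)C(C)(C)O1
F4 | step 19 | aldehyde: ethyl (5Z)-8-[(3R,5R)-5-[(2S)-1-methoxy-1,5-dioxopentan-2-yl]-2,2-dimethyloxolan-3-yl]-6-methyl-2-methylideneoct-5-enoate | O=CCC[C@H](C(=O)OC)[C@H]1C[C@@H](CC/C(C)=C\CCC(=C)C(=O)OCC)C(C)(C)O1
F5 | step 19 | terminal alkene: ethyl (5Z)-8-[(3R,5R)-5-[(2S)-1-methoxy-1-oxohex-5-en-2-yl]-2,2-dimethyloxolan-3-yl]-6-methyl-2-methylideneoct-5-enoate | C=CCC[C@H](C(=O)OC)[C@H]1C[C@@H](CC/C(C)=C\CCC(=C)C(=O)OCC)C(C)(C)O1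
F6 | step 16 | alkylzinc iodide from 26 | COc1ccc(COCCC[C@H](C(=O)OC)[C@H]2C[C@@H](CC/C(C)=C\CC[Zn]I)C(C)(C)O2)cc1
F7 | step 1 | (Z)-[5-(1,3-dioxolan-2-yl)-2-methylpent-1-en-1-yl]copper | [Cu]/C=C(C)\CCCC1OCCO1
F0 | step 24 | none | none
A1 | alternative 1 | 14-membered syn homoallylic alcohol with a Z-enol ether on C4 | C/C1=C/CC/C(CO[Si](C)(C)C(C)(C)C)=C\CC[C@H](/C=C\OCOC)[C@H](O)C[C@@H](CC1)C(C)(C)O[Si](CC)(CC)CC
A2 | alternative 1 | open-chain C3 aldehyde carrying the (R)-α-(methoxymethoxy)allyl tributylstannane | CCCC[Sn](CCCC)(CCCC)[C@@H](OCOC)/C=C/CC/C=C(CO[Si](C)(C)C(C)(C)C)\CC/C=C(C)\CC[C@H](CC=O)C(C)(C)O[Si](CC)(CC)CC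
A3 | alternative 2 | 3-formyl-2,2-dimethyloxolane carrying the C4–C7 arm | CC(C)(C)[Si](C)(C)OCCC[C@H](CO[Si](C(C)C)(C(C)C)C(C)C)[C@H]1C[C@@H](C=O)C(C)(C)O1
A4 | alternative 3 | terpenylic acid, C1 configured as in 39 | O=C1C[C@@H](CC(=O)O)C(C)(C)O1
A5 | alternative 3 | 2-(2,2-dimethyl-3-oxocyclobutyl)acetic acid, C1 configured as in 39 | O=C1C[C@@H](CC(=O)O)C1(C)C
A6 | alternative 3 | (1R,5R)-α-pinene | CC1=CC[C@@H]2C[C@H]1C2(C)C
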